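**Plan**
1. Retrosynthesis: the furanone is opened at the lactone bond O1–C5 with removal of one bromine of the exocyclic CBr2, giving an (E)-3,5-dibromo-2-butylpent-2-en-4-ynoic acid. Removing the alkynyl bromine, then the C4–C5 alkyne (from a 3-bromo-3-iodoacrylate), then the C=CBr2 bond leads back to ethyl 2-oxohexanoate.
2. Enabling feature: ring carbon C5 carries the ring oxygen O1 and a double bond to the CBr2 carbon, so it is the enol ester of a dibromomethyl ketone. That is the result of anti addition of a carboxylate oxygen and Br+ across a 1-bromoalkyne, and the ring alkene C3=C4 holds the C2 carboxyl and the alkyne cis, set up for 5-exo closure.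
3. Forward order: gem-dibromoolefination of the keto ester; chelation-directed Br/Mg exchange and iodination; alkynylation at C–I; saponification with desilylation; then one-flask alkyne C–H bromination and bromolactonisation, which forms the only ring last.
4. Stereochemistry: the target has no stereocentre, and the exocyclic alkene has no geometry because it carries two bromines. The only element to control is the cis relation of carboxyl and alkyne across the open-chain C2=C3 bond, set in step 2 by ester chelation and retained in steps 3 and 4.

Key step: step 5

**Step 1**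
Reactants: 1 ethyl 2-oxohexanoate
Product: 2 ethyl 3,3-dibromo-2-butylacrylate
Conditions: CBr4, PPh3, CH2Cl2, 0 °C to rt
Reagents that add atoms: carbon tetrabromide, BrC(Br)(Br)Br
Why: The ketone carbonyl of an α-keto ester is strongly electrophilic and should undergo Wittig-type gem-dibromoolefination with Ph3P=CBr2 formed in situ (Ramirez olefination, first stage of the Corey–Fuchs sequence); no alkene geometry arises because both new substituents are bromine.

**Step 2**
Reactants: 2 ethyl 3,3-dibromo-2-butylacrylate
Product: 4 ethyl (Z)-3-bromo-2-butyl-3-iodoacrylate, via magnesium carbenoid 3 (not isolated)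
Conditions: iPrMgCl·LiCl, THF, −78 °C; then I2, −78 to 0 °C; aq. Na2S2O3 work-up
Reagents that add atoms: iodine, II; isopropylmagnesium chloride–lithium chloride, CC(C)[Mg]Cl.[Li+].[Cl-] (supplies MgCl to intermediate 3 only)
Why: Bromine–magnesium exchange of a gem-dibromoalkene with the turbo-Grignard reagent should occur at the bromine cis to the ester, whose carbonyl oxygen holds magnesium in a five-membered chelate, and iodinolysis of the alkenylmagnesium carbenoid at −78 °C proceeds with retention, so iodine ends up cis to the ester (chelation-directed halogen–metal exchange, then electrophilic quench).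

**Step 3**
Reactants: 4 ethyl (Z)-3-bromo-2-butyl-3-iodoacrylate; 5 trimethylsilylacetylene
Product: 6 ethyl (E)-3-bromo-2-butyl-5-(trimethylsilyl)pent-2-en-4-ynoate
Conditions: PdCl2(PPh3)2 (cat.), CuI (cat.), Et3N, THF, 0 °C to rt
Reagents that add atoms: trimethylsilylacetylene 5, C#C[Si](C)(C)C
Why: Sonogashira coupling; zerovalent palladium inserts into the C–I bond far faster than into the geminal C–Br bond and the coupling retains alkene geometry, so the alkyne is placed cis to the ester and the vinylic bromine is kept.

**Step 4**
Reactants: 6 ethyl (E)-3-bromo-2-butyl-5-(trimethylsilyl)pent-2-en-4-ynoate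
Product: 7 (E)-3-bromo-2-butylpent-2-en-4-ynoic acid
Conditions: LiOH·H2O, THF/H2O, 0 °C to rt; then cold 1 M HCl
Reagents that add atoms: lithium hydroxide, [Li+].[OH-] (supplies the carboxyl OH oxygen)
Why: Hydroxide should cleave the ethyl ester (saponification) and the alkynyl C–Si bond (protodesilylation) in one operation; once the carboxylate has formed the alkene is a poor acceptor, and the alkene geometry is not touched.

**Step 5**
Reactants: 7 (E)-3-bromo-2-butylpent-2-en-4-ynoic acid
Product: 9 target butenolide 4-bromo-3-butyl-5-(dibromomethylidene)furan-2(5H)-one, via bromoalkyne carboxylate 8 (not isolated)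
Conditions: Br2, aq. NaOH, 0 °C; then NaH2PO4 to pH 7–8, NBS, Bu4NHSO4 (cat.), CH2Cl2/H2O, 0 °C to rt, dark
Reagents that add atoms: bromine, BrBr; N-bromosuccinimide, O=C1CCC(=O)N1Br
Why: In alkaline hypobromite only the acidic alkyne C–H is brominated, giving bromoalkyne carboxylate 8; at pH 7–8 NBS then delivers Br+ to the bromine-bearing alkyne terminus while the cis carboxylate oxygen adds anti to the internal alkyne carbon. The closest known reaction type is the halo enol lactonisation of alkynoic acids, as in the NBS/KHCO3 cyclisation of 5-halo-4-pentynoic acids and of (Z)-2-en-4-ynoic acids to halomethylidene lactones. The furanone ring closes in the 5-exo-dig mode by forming the bond between the ring oxygen and C5. No stereocentre is formed, and because both substituents of the new exocyclic carbon are bromine the anti course of the addition leaves no geometry to control. The step needs 5-exo over 6-endo closure and C–H bromination before ring closure. The first should be secured by the bromine already on the alkyne terminus, which directs the oxygen nucleophile to the internal carbon (as in the NBS/water conversion of 1-bromoalkynes into α,α-dibromoketones), and by the rigid (E)-alkene that holds the carboxylate oxygen next to that carbon; the second by the pH switch, since hypobromite anion does not attack the alkyne π bond.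

**Compound list**
1 | ethyl 2-oxohexanoate | CCCCC(=O)C(=O)OCC | starting material
2 | ethyl 3,3-dibromo-2-butylacrylate | CCCCC(=C(Br)Br)C(=O)OCC | intermediate
3 | ethyl (E)-3-bromo-2-butyl-3-(chloromagnesio)acrylate (magnesium cis to the ester) | CCCC/C(=C(\Br)[Mg]Cl)C(=O)OCC | intermediate (not isolated)
4 | ethyl (Z)-3-bromo-2-butyl-3-iodoacrylate (iodine cis to the ester) | CCCC/C(=C(\Br)I)C(=O)OCC | intermediate
5 | trimethylsilylacetylene | C#C[Si](C)(C)C | starting material
6 | ethyl (E)-3-bromo-2-butyl-5-(trimethylsilyl)pent-2-en-4-ynoate (alkyne cis to the ester) | CCCC/C(=C(\Br)C#C[Si](C)(C)C)C(=O)OCC | intermediate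
7 | (E)-3-bromo-2-butylpent-2-en-4-ynoic acid | CCCC/C(=C(\Br)C#C)C(=O)O | intermediate
8 | sodium (E)-3,5-dibromo-2-butylpent-2-en-4-ynoate | CCCC/C(=C(\Br)C#CBr)C(=O)[O-].[Na+] | intermediate (not isolated)
9 | 4-bromo-3-butyl-5-(dibromomethylidene)furan-2(5H)-one | CCCCC1=C(Br)C(=C(Br)Br)OC1=O | target

**Step count:** 5 steps in total; longest linear sequence 5 steps.

**Steps most likely to fail**

Step 5. Ring closure on the terminal alkyne may outrun its C–H bromination, or the bromoalkyne may close in the 6-endo sense to a pyranone. Fallback: ring closure and the second exocyclic bromination are separated. Setting out from 7, NBS/KHCO3 (CH2Cl2/H2O, Bu4NHSO4) should give, by 5-exo-dig bromolactonisation of the terminal alkyne, (E)-4-bromo-5-(bromomethylidene)-3-butylfuran-2(5H)-one F1. Br2 in CH2Cl2 should add across the exocyclic enol double bond to give racemic 4,5-dibromo-3-butyl-5-(dibromomethyl)furan-2(5H)-one F2. DBU (CH2Cl2, 0 °C) should then remove HBr (the C5 bromine and the CHBr2 hydrogen), and the route is rejoined at 9.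

Step 2. Exchange may occur at the bromine trans to the ester, or the α-bromo alkenylmagnesium species may be lost by 1,2-shift on warming. Fallback: a carboxylate is used as the directing group. Setting out from 2, LiOH (THF/H2O) should give 3,3-dibromo-2-butylacrylic acid F3. n-BuLi (2 equiv, THF, −100 °C) should form, by carboxylate-directed bromine–lithium exchange, the dianion lithium (E)-3-bromo-2-butyl-3-lithioacrylate F4. Iodine should convert it into (Z)-3-bromo-2-butyl-3-iodoacrylic acid F5, and EtI/K2CO3 (DMF) re-esterifies to rejoin the route at 4.

Step 4. Hydroxide may attack the bromine-bearing alkene carbon (addition–elimination) or the alkyne terminus (1,6-addition) instead of the ester carbonyl. Fallback: the free acid is bypassed. Setting out from 6, NBS with AgNO3 (cat.) in acetone should exchange silicon for bromine to give ethyl (E)-3,5-dibromo-2-butylpent-2-en-4-ynoate F6. Br2 in CH2Cl2 should then close the ring through the ester carbonyl oxygen (5-exo-dig), with bromide removing the ethyl group from the oxocarbenium ion (electrophilic cyclisation of a (Z)-2-en-4-ynoate ester), which rejoins the route at 9.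

**Further compounds**
F1 | step 5 | (E)-4-bromo-5-(bromomethylidene)-3-butylfuran-2(5H)-one | CCCCC1=C(Br)/C(=C\Br)OC1=O
F2 | step 5 | racemic 4,5-dibromo-3-butyl-5-(dibromomethyl)furan-2(5H)-one | CCCCC1=C(Br)C(Br)(C(Br)Br)OC1=O
F3 | step 2 | 3,3-dibromo-2-butylacrylic acid | CCCCC(=C(Br)Br)C(=O)O
F4 | step 2 | lithium (E)-3-bromo-2-butyl-3-lithioacrylate | CCCC/C(=C(\Br)[Li])C(=O)[O-].[Li+]
F5 | step 2 | (Z)-3-bromo-2-butyl-3-iodoacrylic acid | CCCC/C(=C(\Br)I)C(=O)O
F6 | step 4 | ethyl (E)-3,5-dibromo-2-butylpent-2-en-4-ynoate | CCCC/C(=C(\Br)C#CBr)C(=O)OCC
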